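**Retrosynthetic overview**

1. The target comes from (12E)-labda-12,14-diene-6α,8α-diol 22 by late angeloylation at O6. The C13–C15 diene end is built by two Wittig steps on a C12 aldehyde; 8α-OH and the C17 methyl come from α-face epoxidation and hydride opening of a C8=C17 methylene; 6α-OH comes from thermodynamic reduction of a C6 ketone.
2. Ring B is closed last, at C7–C8, by a gold-catalysed Conia-ene-type carbocyclisation: C7 (terminus of the C6 silyl enol ether) adds to C8 of a C8≡C17 alkyne on C9. One operation gives ring B, the C6 carbonyl and the C8=C17 methylene.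
3. Enabling feature: the 1,3-dioxygenated C6–C7–C8 array of ring B. The methyl carbinol C8(C17) is a hydrated alkyne terminus and C6/C7 is an enol, while the two arms at C5 and C10 sit trans-diequatorial on ring A.
4. The monocyclic precursor comes from an Ireland–Claisen rearrangement (C9–C10 bond, C10 quaternary centre and C9 in one step, 1,3-chirality transfer from a CBS-derived carbinol), then hydroboration (C5–H, C6 oxygen) and aldehyde-to-alkyne homologation.
5. Ring order: ring A is purchased (β-cyclocitral); ring B is formed in step 10.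

Key step: step 10

Remark: skeletal atoms carry labdane numbers (C1–C20) throughout; α is the face opposite the C10 methyl group.

**Route**

Step 1
Reactants: 1 β-cyclocitral (2,6,6-trimethylcyclohex-1-ene-1-carbaldehyde)
Product: 2 rac-1-(2,6,6-trimethylcyclohex-1-en-1-yl)ethan-1-ol
Conditions: MeMgBr, THF, 0 °C; aq. NH4Cl
Reagents that add atoms: methylmagnesium bromide, C[Mg]Br
Why: Grignard 1,2-addition to the hindered, non-enolisable enal should give the racemic allylic carbinol, whose stereocentre is erased in step 2 and set in step 3.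

Step 2
Reactants: 2 rac-1-(2,6,6-trimethylcyclohex-1-en-1-yl)ethan-1-ol
Product: 3 1-(2,6,6-trimethylcyclohex-1-en-1-yl)ethan-1-one
Conditions: Dess–Martin periodinane, CH2Cl2, 0 °C to rt
Reagents that add atoms: none
Why: Dess–Martin oxidation should convert the allylic alcohol into the twisted enone under conditions that do not ionise the allylic C–O bond.

Step 3
Reactants: 3 1-(2,6,6-trimethylcyclohex-1-en-1-yl)ethan-1-one
Product: 4 (R)-1-(2,6,6-trimethylcyclohex-1-en-1-yl)ethan-1-ol
Conditions: (S)-2-methyl-CBS-oxazaborolidine (10 mol %), BH3·SMe2, THF, −20 °C; MeOH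
Reagents that add atoms: none
Why: In this Corey–Bakshi–Shibata reduction the bulky cyclohexenyl group acts as the large and methyl as the small substituent, so the (S)-oxazaborolidine–borane complex should deliver hydride to the face that gives the (R)-carbinol, as with aryl methyl ketones.

Step 4
Reactants: 4 (R)-1-(2,6,6-trimethylcyclohex-1-en-1-yl)ethan-1-ol; 5 4-(benzyloxy)butanoic acid
Product: 6 (R)-1-(2,6,6-trimethylcyclohex-1-en-1-yl)ethyl 4-(benzyloxy)butanoate
Conditions: DCC, DMAP (cat.), CH2Cl2, 0 °C to rt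
Reagents that add atoms: none
Why: Steglich esterification should acylate the secondary allylic alcohol under neutral conditions with the carbinol configuration unchanged.

Step 5
Reactants: 6 (R)-1-(2,6,6-trimethylcyclohex-1-en-1-yl)ethyl 4-(benzyloxy)butanoate
Product: 9 (2R)-4-(benzyloxy)-2-[(1R,2E)-2-ethylidene-1,3,3-trimethylcyclohexyl]butanoic acid, via silyl ketene acetal 7 (not isolated), via trimethylsilyl ester 8 (not isolated)
Conditions: LiN(iPr)2, THF/DMPU, −78 °C; Me3SiCl; −78 °C to 65 °C; aq. HCl
Reagents that add atoms: none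
Why: In this Ireland–Claisen rearrangement, enolisation in the presence of DMPU should give the (Z)-silyl ketene acetal, which rearranges through a chair transition state with the carbinol hydrogen eclipsing the ring double bond (least allylic 1,3-strain), so that the C6 configuration is transferred to the new C10 quaternary centre, the ketene acetal geometry sets C9, and the ethylidene forms with E geometry.

Step 6
Reactants: 9 (2R)-4-(benzyloxy)-2-[(1R,2E)-2-ethylidene-1,3,3-trimethylcyclohexyl]butanoic acid
Product: 11 (2R)-4-(benzyloxy)-2-[(1R,2S)-2-[(1R)-1-hydroxyethyl]-1,3,3-trimethylcyclohexyl]butan-1-ol, via bis-borane adduct 10 (not isolated)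
Conditions: BH3·THF (excess), THF, 0 °C to 40 °C; NaOH, H2O2, 0 °C to rt
Reagents that add atoms: hydrogen peroxide, OO
Why: Borane should reduce the carboxylic acid and hydroborate the ethylidene with boron at the less substituted C6, adding from the α face opposite the two syn-axial methyl groups (C10 methyl and the β methyl on C4), which sets 5α-H before oxidation with retention (hydroboration–oxidation).

Step 7
Reactants: 11 (2R)-4-(benzyloxy)-2-[(1R,2S)-2-[(1R)-1-hydroxyethyl]-1,3,3-trimethylcyclohexyl]butan-1-ol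
Product: 12 (2R)-2-[(1R,2S)-2-acetyl-1,3,3-trimethylcyclohexyl]-4-(benzyloxy)butanal
Conditions: (COCl)2, DMSO, CH2Cl2, −78 °C; Et3N, −78 °C to −20 °C; used crude
Reagents that add atoms: none
Why: Swern oxidation activates both hydroxyls as alkoxysulfonium salts before any carbonyl is present, which should avoid lactol and lactone formation and leave the α-stereocentres C5 and C9 untouched.

Step 8
Reactants: 12 (2R)-2-[(1R,2S)-2-acetyl-1,3,3-trimethylcyclohexyl]-4-(benzyloxy)butanal
Product: 13 1-[(1S,2R)-2-[(3S)-5-(benzyloxy)pent-1-yn-3-yl]-2,6,6-trimethylcyclohexyl]ethan-1-one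
Conditions: (MeO)2P(O)CHN2, KOC(CH3)3, THF, −78 °C to 0 °C
Reagents that add atoms: dimethyl (diazomethyl)phosphonate, [N-]=[N+]=CP(=O)(OC)OC
Why: In this Seyferth–Gilbert homologation the preformed phosphonate anion should add to the aldehyde at −78 °C much faster than to the hindered methyl ketone or than the ketone enolises, and loss of N2 with 1,2-hydride shift gives the terminal alkyne with C9 unchanged.

Step 9
Reactants: 13 1-[(1S,2R)-2-[(3S)-5-(benzyloxy)pent-1-yn-3-yl]-2,6,6-trimethylcyclohexyl]ethan-1-one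
Product: 14 tert-butyl({1-[(1S,2R)-2-[(3S)-5-(benzyloxy)pent-1-yn-3-yl]-2,6,6-trimethylcyclohexyl]ethenyl}oxy)dimethylsilane
Conditions: TBSOTf, Et3N, CH2Cl2, 0 °C
Reagents that add atoms: tert-butyldimethylsilyl trifluoromethanesulfonate, CC(C)(C)[Si](C)(C)OS(=O)(=O)C(F)(F)F
Why: Soft enolisation and O-silylation should give only the terminal silyl enol ether (C6=C7), because enolisation toward C5 would create a tetrasubstituted alkene flanked by two quaternary carbons.

Step 10
Reactants: 14 tert-butyl({1-[(1S,2R)-2-[(3S)-5-(benzyloxy)pent-1-yn-3-yl]-2,6,6-trimethylcyclohexyl]ethenyl}oxy)dimethylsilane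
Product: 16 (5S,9S,10R)-12-(benzyloxy)-13,14,15,16-tetranorlabd-8(17)-en-6-one, via vinylgold oxocarbenium 15 (not isolated)
Conditions: Ph3PAuCl (5 mol %), AgBF4 (5 mol %), CH2Cl2/MeOH 10:1, 25–40 °C
Reagents that add atoms: none
Why: The cationic phosphine complex of monovalent gold binds the terminal alkyne as a π-acid, and the enol ether terminus C7 attacks the internal alkyne carbon C8 anti to gold; the vinylgold silyloxocarbenium ion then loses its silyl group to methanol and is protodeaurated, which frees the catalyst. The closest known reaction type is the gold-catalysed Conia-ene-type exo-dig carbocyclisation of silyl enol ethers onto tethered terminal alkynes, known for five- and six-membered rings. Ring B closes in a 6-(enolendo)-exo-dig mode. No new stereocentre is formed: the trans ring fusion follows from the diequatorial arms at C5 and C10 already in place, and C5, C9 and C10 are not touched under these neutral conditions. The step needs attack at C8 and not at C17, and C- not O-attack; Markovnikov polarisation of the gold-bound terminal alkyne together with six- over seven-membered ring size secures the first, the soft carbon terminus of the enol ether the second. In one operation it should form the C7–C8 bond, ring B, the C6 carbonyl and the C8=C17 methylene that carries both the future C17 methyl and the site of the C8 oxygen.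

Step 11
Reactants: 16 (5S,9S,10R)-12-(benzyloxy)-13,14,15,16-tetranorlabd-8(17)-en-6-one
Product: 17 (5S,6S,9S,10R)-13,14,15,16-tetranorlabd-8(17)-ene-6,12-diol
Conditions: Li, NH3(l), THF, t-BuOH, −78 °C; NH4Cl
Reagents that add atoms: none
Why: Dissolving-metal reduction should give the thermodynamically favoured equatorial 6α-alcohol (the axial 6β position is syn-axial to the C10 methyl and the β methyl on C4) and cleave the benzyl ether, while the isolated exocyclic alkene is inert and tert-butanol protonates the ketyl before amide can enolise toward C7.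

Step 12
Reactants: 17 (5S,6S,9S,10R)-13,14,15,16-tetranorlabd-8(17)-ene-6,12-diol
Product: 18 (5S,6S,9S,10R)-6-hydroxy-13,14,15,16-tetranorlabd-8(17)-en-12-al
Conditions: TEMPO (cat.), PhI(OAc)2, CH2Cl2, rt
Reagents that add atoms: none
Why: Oxoammonium (TEMPO) oxidation should be selective for the primary alcohol over the hindered secondary 6α-hydroxyl and leave the alkene alone.

Step 13
Reactants: 18 (5S,6S,9S,10R)-6-hydroxy-13,14,15,16-tetranorlabd-8(17)-en-12-al
Product: 19 (5S,6S,9S,10R,12E)-6-hydroxy-15-norlabda-8(17),12-dien-14-al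
Conditions: Ph3P=C(CH3)CHO, toluene, 90 °C
Reagents that add atoms: 2-(triphenylphosphoranylidene)propanal, CC(C=O)=P(c1ccccc1)(c1ccccc1)c1ccccc1
Why: Wittig olefination with the stabilised α-methyl ylide should give the (E)-trisubstituted enal.

Step 14
Reactants: 19 (5S,6S,9S,10R,12E)-6-hydroxy-15-norlabda-8(17),12-dien-14-al
Product: 20 (5S,6S,8R,9R,10S,12E)-8,17-epoxy-6-hydroxy-15-norlabd-12-en-14-al
Conditions: mCPBA, CH2Cl2, 0 °C; aq. NaHCO3/Na2S2O3 work-up
Reagents that add atoms: 3-chloroperbenzoic acid, OOC(=O)c1cccc(Cl)c1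
Why: In this Prilezhaev epoxidation the electron-rich 1,1-disubstituted C8=C17 alkene should react in preference to the electron-poor enal alkene, and the peracid should approach from the α face, away from the syn-axial C10 methyl, which places the oxygen on C8 in the α (equatorial) position.

Step 15
Reactants: 20 (5S,6S,8R,9R,10S,12E)-8,17-epoxy-6-hydroxy-15-norlabd-12-en-14-al
Product: 21 (5S,6S,8R,9R,10S,12E)-8,17-epoxylabda-12,14-dien-6-ol
Conditions: Ph3PCH3Br, KN(SiMe3)2 (excess), THF, −78 °C to 0 °C
Reagents that add atoms: methyltriphenylphosphonium bromide, C[P+](c1ccccc1)(c1ccccc1)c1ccccc1.[Br-]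
Why: Wittig methylenation of the enal should complete the (12E)-diene, and the hindered spiro-epoxide should not be opened by the ylide at low temperature.

Step 16
Reactants: 21 (5S,6S,8R,9R,10S,12E)-8,17-epoxylabda-12,14-dien-6-ol
Product: 22 (5S,6S,8R,9R,10S,12E)-labda-12,14-diene-6,8-diol
Conditions: LiAlH4, THF, 0 °C to rt; aq. NaOH work-up
Reagents that add atoms: none
Why: SN2 hydride opening at the unhindered primary C17 should turn the epoxide into the C17 methyl and leave the α-oxygen on C8, so C8 keeps the configuration set in step 14.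

Step 17
Reactants: 22 (5S,6S,8R,9R,10S,12E)-labda-12,14-diene-6,8-diol; 23 angelic acid
Product: 25 (5S,6S,8R,9R,10S,12E)-6-[(Z)-2-methylbut-2-enoyloxy]labda-12,14-dien-8-ol (target CNP0582767.1), via mixed anhydride 24 (not isolated)
Conditions: 2,4,6-trichlorobenzoyl chloride, Et3N, toluene, rt; then 22, 80 °C
Reagents that add atoms: none
Why: Yamaguchi-type esterification through the mixed anhydride should acylate the secondary equatorial 6α-hydroxyl and not the tertiary 8α-hydroxyl, with attack at the less hindered angeloyl carbonyl and, in the absence of a nucleophilic catalyst, without Z to E isomerisation to the tiglate.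

**Compound list**

1 | β-cyclocitral (2,6,6-trimethylcyclohex-1-ene-1-carbaldehyde) | CC1=C(C=O)C(C)(C)CCC1 | starting material
2 | rac-1-(2,6,6-trimethylcyclohex-1-en-1-yl)ethan-1-ol | CC(O)C1=C(C)CCCC1(C)C | intermediate
3 | 1-(2,6,6-trimethylcyclohex-1-en-1-yl)ethan-1-one | CC(=O)C1=C(C)CCCC1(C)C | intermediate
4 | (R)-1-(2,6,6-trimethylcyclohex-1-en-1-yl)ethan-1-ol | C[C@@H](O)C1=C(C)CCCC1(C)C | intermediate
5 | 4-(benzyloxy)butanoic acid | OC(=O)CCCOCc1ccccc1 | starting material
6 | (R)-1-(2,6,6-trimethylcyclohex-1-en-1-yl)ethyl 4-(benzyloxy)butanoate | C[C@@H](OC(=O)CCCOCc1ccccc1)C1=C(C)CCCC1(C)C | intermediate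
7 | (Z)-O-trimethylsilyl ketene acetal of 6 (CH2CH2OBn cis to OSiMe3) | C[C@@H](O/C(=C/CCOCc1ccccc1)O[Si](C)(C)C)C1=C(C)CCCC1(C)C | intermediate
8 | trimethylsilyl (2R)-4-(benzyloxy)-2-[(1R,2E)-2-ethylidene-1,3,3-trimethylcyclohexyl]butanoate | C[Si](C)(C)OC(=O)[C@H](CCOCc1ccccc1)[C@@]1(C)CCCC(C)(C)/C1=C\C | intermediate
9 | (2R)-4-(benzyloxy)-2-[(1R,2E)-2-ethylidene-1,3,3-trimethylcyclohexyl]butanoic acid | OC(=O)[C@H](CCOCc1ccccc1)[C@@]1(C)CCCC(C)(C)/C1=C\C | intermediate
10 | bis-borane adduct (C6 alkylborane, C8 alkoxyborane) | BOC[C@H](CCOCc1ccccc1)[C@@]1(C)CCCC(C)(C)[C@@H]1[C@@H](C)B | intermediate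
11 | (2R)-4-(benzyloxy)-2-[(1R,2S)-2-[(1R)-1-hydroxyethyl]-1,3,3-trimethylcyclohexyl]butan-1-ol | OC[C@H](CCOCc1ccccc1)[C@@]1(C)CCCC(C)(C)[C@@H]1[C@@H](C)O | intermediate
12 | (2R)-2-[(1R,2S)-2-acetyl-1,3,3-trimethylcyclohexyl]-4-(benzyloxy)butanal | O=C[C@H](CCOCc1ccccc1)[C@@]1(C)CCCC(C)(C)[C@@H]1C(C)=O | intermediate
13 | 1-[(1S,2R)-2-[(3S)-5-(benzyloxy)pent-1-yn-3-yl]-2,6,6-trimethylcyclohexyl]ethan-1-one | C#C[C@H](CCOCc1ccccc1)[C@@]1(C)CCCC(C)(C)[C@@H]1C(C)=O | intermediate
14 | tert-butyl({1-[(1S,2R)-2-[(3S)-5-(benzyloxy)pent-1-yn-3-yl]-2,6,6-trimethylcyclohexyl]ethenyl}oxy)dimethylsilane | C#C[C@H](CCOCc1ccccc1)[C@@]1(C)CCCC(C)(C)[C@@H]1C(=C)O[Si](C)(C)C(C)(C)C | intermediate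
15 | vinylgold silyloxocarbenium tetrafluoroborate (gold on C17, anti to C7) | C(c1ccccc1)OCC[C@@H]1[C@@]2(C)CCCC(C)(C)[C@@H]2C(=[O+][Si](C)(C)C(C)(C)C)C/C1=C/[Au-][P+](c1ccccc1)(c1ccccc1)c1ccccc1.F[B-](F)(F)F | intermediate
16 | (5S,9S,10R)-12-(benzyloxy)-13,14,15,16-tetranorlabd-8(17)-en-6-one | C(c1ccccc1)OCC[C@@H]1[C@@]2(C)CCCC(C)(C)[C@@H]2C(=O)CC1=C | intermediate
17 | (5S,6S,9S,10R)-13,14,15,16-tetranorlabd-8(17)-ene-6,12-diol (6α-OH) | OCC[C@@H]1[C@@]2(C)CCCC(C)(C)[C@@H]2[C@@H](O)CC1=C | intermediate
18 | (5S,6S,9S,10R)-6-hydroxy-13,14,15,16-tetranorlabd-8(17)-en-12-al | O=CC[C@@H]1[C@@]2(C)CCCC(C)(C)[C@@H]2[C@@H](O)CC1=C | intermediate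
19 | (5S,6S,9S,10R,12E)-6-hydroxy-15-norlabda-8(17),12-dien-14-al | O=C/C(C)=C/C[C@@H]1[C@@]2(C)CCCC(C)(C)[C@@H]2[C@@H](O)CC1=C | intermediate
20 | (5S,6S,8R,9R,10S,12E)-8,17-epoxy-6-hydroxy-15-norlabd-12-en-14-al (8α,17-epoxide) | O=C/C(C)=C/C[C@@H]1[C@@]2(C)CCCC(C)(C)[C@@H]2[C@@H](O)C[C@]13CO3 | intermediate
21 | (5S,6S,8R,9R,10S,12E)-8,17-epoxylabda-12,14-dien-6-ol | C=C/C(C)=C/C[C@@H]1[C@@]2(C)CCCC(C)(C)[C@@H]2[C@@H](O)C[C@]13CO3 | intermediate
22 | (5S,6S,8R,9R,10S,12E)-labda-12,14-diene-6,8-diol (6α,8α) | C=C/C(C)=C/C[C@@H]1[C@@]2(C)CCCC(C)(C)[C@@H]2[C@@H](O)C[C@@]1(C)O | intermediate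
23 | angelic acid [(Z)-2-methylbut-2-enoic acid] | C/C=C(/C)C(=O)O | starting material
24 | angelic 2,4,6-trichlorobenzoic anhydride | C/C=C(/C)C(=O)OC(=O)c1c(Cl)cc(Cl)cc1Cl | intermediate
25 | (5S,6S,8R,9R,10S,12E)-6-[(Z)-2-methylbut-2-enoyloxy]labda-12,14-dien-8-ol (CNP0582767.1) | C=C/C(C)=C/C[C@@H]1[C@@]2(C)CCCC(C)(C)[C@@H]2[C@@H](OC(=O)/C(C)=C\C)C[C@@]1(C)O | target

**Step count and risks**

Total steps: 17. Longest linear sequence: 17 steps (1 to 25); 5 and 23 are purchased.

Steps most likely to fail:

1. Step 10. The gold-bound alkyne may be hydrated, or the enol ether may lose its silyl group before the C7–C8 bond forms, so that the open-chain ketone is returned; attack at C17 (seven-membered ring) is a lesser concern. The fallback sets out from 14 and comes back at 16 by a radical ring closure. Treatment of 14 with N-bromosuccinimide in THF at −78 °C should give 2-bromo-1-[(1S,2R)-2-[(3S)-5-(benzyloxy)pent-1-yn-3-yl]-2,6,6-trimethylcyclohexyl]ethan-1-one F1. Slow addition of Bu3SnH with AIBN in benzene at 80 °C should then generate the α-keto radical at C7, which cyclises 6-exo-dig onto C8; the vinyl radical abstracts hydrogen to give 16.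

2. Step 5. The [3,3] shift joins a tertiary carbon to a fully substituted alkene carbon and may be slower than decomposition of the silyl ketene acetal, and loss of ketene acetal geometry would erode control at C9. The fallback sets out from 4 and comes back at 9. Johnson–Claisen rearrangement of 4 with triethyl orthoacetate and catalytic propanoic acid at 135 °C forms a less congested primary-to-quaternary bond with the same chirality transfer and should give ethyl 2-[(1R,2E)-2-ethylidene-1,3,3-trimethylcyclohexyl]acetate F2. Enolate alkylation (LiN(iPr)2, THF/DMPU, −78 °C, then 2-(benzyloxy)ethyl iodide) should give ethyl (2R)-4-(benzyloxy)-2-[(1R,2E)-2-ethylidene-1,3,3-trimethylcyclohexyl]butanoate F3, with the C9 epimer to be removed by chromatography. Saponification (LiOH, aqueous THF/MeOH) returns 9.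

3. Step 11. Amide formed during the reduction may move the exocyclic double bond into conjugation with the ketone before electron transfer, leading to over-reduction, or protonation may be incompletely equatorial-selective. The fallback sets out from 16 and comes back at 17. NaBH4 in MeOH at 0 °C should give the axial alcohol (5S,6R,9S,10R)-12-(benzyloxy)-13,14,15,16-tetranorlabd-8(17)-en-6-ol F4. Meerwein–Ponndorf–Verley/Oppenauer equilibration (Al(OiPr)3, iPrOH, catalytic acetone, toluene, reflux) should convert it into the equatorial alcohol (5S,6S,9S,10R)-12-(benzyloxy)-13,14,15,16-tetranorlabd-8(17)-en-6-ol F5. Reductive debenzylation with Li and 4,4'-di-tert-butylbiphenyl in THF at −78 °C then gives 17.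

Further compounds
F1 | step 10 | 2-bromo-1-[(1S,2R)-2-[(3S)-5-(benzyloxy)pent-1-yn-3-yl]-2,6,6-trimethylcyclohexyl]ethan-1-one | C#C[C@H](CCOCc1ccccc1)[C@@]1(C)CCCC(C)(C)[C@@H]1C(=O)CBr
F2 | step 5 | ethyl 2-[(1R,2E)-2-ethylidene-1,3,3-trimethylcyclohexyl]acetate | CCOC(=O)C[C@@]1(C)CCCC(C)(C)/C1=C\C
F3 | step 5 | ethyl (2R)-4-(benzyloxy)-2-[(1R,2E)-2-ethylidene-1,3,3-trimethylcyclohexyl]butanoate | CCOC(=O)[C@H](CCOCc1ccccc1)[C@@]1(C)CCCC(C)(C)/C1=C\C
F4 | step 11 | (5S,6R,9S,10R)-12-(benzyloxy)-13,14,15,16-tetranorlabd-8(17)-en-6-ol | C(c1ccccc1)OCC[C@@H]1[C@@]2(C)CCCC(C)(C)[C@@H]2[C@H](O)CC1=C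
F5 | step 11 | (5S,6S,9S,10R)-12-(benzyloxy)-13,14,15,16-tetranorlabd-8(17)-en-6-ol | C(c1ccccc1)OCC[C@@H]1[C@@]2(C)CCCC(C)(C)[C@@H]2[C@@H](O)CC1=C
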